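**Retrosynthetic overview**

1. Target 10 ⇐ benzoylation and desilylation of epoxy diol 8 ⇐ hydroxyl-directed epoxidation of dienyl diol 7 (the oxirane is the last ring, placed cis to the C2 oxygen).
2. 7 ⇐ ester reduction of mono-silylated cis-dihydrodiol ester 6 ⇐ catalytic enantio- and site-selective silylation (kinetic resolution) of racemic diol ester 5.
3. 5 ⇐ key step: methoxide-triggered semibenzilic 1,2-vinyl shift that contracts the seven-membered ring of syn-bis-epoxy enone 3 to the cyclohexadiene; both oxiranes end up as the cis-diol.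
4. 3 ⇐ tropone 1 + singlet oxygen, then Co(II)-induced endoperoxide → syn-bis-epoxide rearrangement in one pot.
5. Ring order: cycloheptatrienone (bought) → two oxiranes → six-membered carbocycle (ring contraction) → oxirane.

Assumptions: compounds 2–5 are racemic and are drawn as the enantiomer that is carried on. The antipode of the silylation catalyst that matches the (5R,6S)-diol is fixed by one pilot run. In the bicyclic names, C1 is the quaternary oxirane carbon and C6 the oxirane CH.

**Route**

Step 1
Reactants: 1 tropone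
Product: 3 rac-syn-2,3:4,5-diepoxycyclohept-6-en-1-one, via tropone endoperoxide 2 (not isolated)
Conditions: O2, TPP (1 mol %), hν (visible), CH2Cl2, −20 °C; then CoTPP (5 mol %), −20 → 0 °C
Reagents that add atoms: dioxygen (O=O)
Why: Dye-sensitised singlet-oxygen [4+2] cycloaddition across C2–C5 of tropone gives the bicyclic endoperoxide, and the Co(II)-porphyrin endoperoxide → bis-epoxide rearrangement (O–O homolysis, each oxyl adding to the bridging alkene on its own face) puts both oxiranes on one face, which fixes the later cis C2/C3 oxygen relationship (racemic).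

Step 2
Reactants: 3 rac-syn-2,3:4,5-diepoxycyclohept-6-en-1-one
Product: 5 rac-methyl cis-5,6-dihydroxycyclohexa-1,3-diene-1-carboxylate, via epoxy hydroxy ester 4 (not isolated)
Conditions: NaOMe (0.3 equiv), MeOH–THF, −40 → 0 °C; pH 7 buffer
Reagents that add atoms: methanol (CO)
Why: Proposed new method: methoxide adds to the ketone and the tetrahedral alkoxide undergoes a semibenzilic (quasi-Favorskii) 1,2-shift of the vinylic α′-carbon onto the α-carbon, with the α,β-oxirane C–O as leaving group (the flexible seven-membered ring can place the migrating bond antiperiplanar to that C–O; 7 → 6 ring contraction, β-C–O retained), then the doubly activated α-H of the resulting β,γ-unsaturated ester 4 is removed and a vinylogous E1cB opens the second oxirane to the conjugated dienoate with retention at both carbinol carbons, so the syn-bis-epoxide becomes the cis-diol; the closest known reactions are the quasi-Favorskii contraction of α-halo ketones lacking α′-H and the base-induced Favorskii-type contraction of α,β-epoxy ketones to β-hydroxy acids.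

Step 3
Reactants: 5 rac-methyl cis-5,6-dihydroxycyclohexa-1,3-diene-1-carboxylate
Product: 6 methyl (5R,6S)-6-hydroxy-5-(triethylsilyloxy)cyclohexa-1,3-diene-1-carboxylate
Conditions: Hoveyda–Snapper tert-leucine-derived imidazole catalyst (30 mol %), Et3SiCl (0.55 equiv), i-Pr2NEt (0.6 equiv), THF, −40 °C, 48 h
Reagents that add atoms: chlorotriethylsilane (CC[Si](Cl)(CC)CC)
Why: Catalytic enantio- and site-selective silylation (kinetic resolution of a syn-1,2-diol) silylates only the less hindered distal 5-OH of the (5R,6S)-enantiomer, so one step resolves the racemate (at most 50 % yield, ent-5 is recovered) and differentiates the two hydroxyls.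

Step 4
Reactants: 6 methyl (5R,6S)-6-hydroxy-5-(triethylsilyloxy)cyclohexa-1,3-diene-1-carboxylate
Product: 7 (1S,6R)-2-(hydroxymethyl)-6-(triethylsilyloxy)cyclohexa-2,4-dien-1-ol
Conditions: DIBAL-H (3.5 equiv), CH2Cl2, −78 °C; Rochelle salt
Reagents that add atoms: none
Why: DIBAL-H 1,2-reduction of the dienoate ester gives the primary allylic alcohol, while the silyl ether, the diene and both stereocentres are untouched at −78 °C under a neutral work-up.

Step 5
Reactants: 7 (1S,6R)-2-(hydroxymethyl)-6-(triethylsilyloxy)cyclohexa-2,4-dien-1-ol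
Product: 8 (1R,2R,3R,6S)-1-(hydroxymethyl)-3-(triethylsilyloxy)-7-oxabicyclo[4.1.0]hept-4-en-2-ol
Conditions: VO(acac)2 (3 mol %), t-BuOOH (1.2 equiv, decane), CH2Cl2, 0 °C
Reagents that add atoms: tert-butyl hydroperoxide (CC(C)(C)OO)
Why: Vanadium-catalysed hydroxyl-directed epoxidation (Sharpless VO(acac)2/TBHP) delivers oxygen only to the trisubstituted alkene flanked by the two free hydroxyls and syn to the ring hydroxyl, which sets both oxirane stereocentres cis to the C2 and C3 oxygens; the alkene next to the silyl ether is not directed.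

Step 6
Reactants: 8 (1R,2R,3R,6S)-1-(hydroxymethyl)-3-(triethylsilyloxy)-7-oxabicyclo[4.1.0]hept-4-en-2-ol
Product: 10 [(1S,2R,3R,6S)-2-(benzoyloxy)-3-hydroxy-7-oxabicyclo[4.1.0]hept-4-en-1-yl]methyl benzoate, via silyl dibenzoate 9 (not isolated)
Conditions: Bz2O (3 equiv), DMAP (0.3 equiv), pyridine, CH2Cl2, 0 → 23 °C; then HF·pyridine, THF, 0 °C
Reagents that add atoms: benzoic anhydride (O=C(OC(=O)c1ccccc1)c1ccccc1)
Why: DMAP-catalysed benzoylation esterifies the primary and the only free secondary hydroxyl, and HF·pyridine then cleaves the triethylsilyl ether under mildly acidic conditions in which DMAP is protonated (no further acylation) and base-promoted benzoate migration cannot occur, so the 3-OH is freed next to the 2-benzoate with the vinyl epoxide intact.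

**Compound list**

1 | tropone (cyclohepta-2,4,6-trien-1-one) | O=C1C=CC=CC=C1 | starting material
2 | rac-6,7-dioxabicyclo[3.2.2]nona-3,8-dien-2-one (tropone 2,5-endoperoxide) | O=C1C=C[C@@H]2C=C[C@H]1OO2 | intermediate
3 | rac-syn-2,3:4,5-diepoxycyclohept-6-en-1-one (both oxirane oxygens on one face) | O=C1C=C[C@H]2O[C@H]2[C@H]3O[C@@H]13 | intermediate
4 | rac-methyl 5-hydroxy-7-oxabicyclo[4.1.0]hept-2-ene-4-carboxylate (as alkoxide; OH cis to the oxirane oxygen) | COC(=O)[C@H]1C=C[C@H]2O[C@H]2[C@H]1O | intermediate
5 | rac-methyl cis-5,6-dihydroxycyclohexa-1,3-diene-1-carboxylate ((5R,6S) drawn) | COC(=O)C1=CC=C[C@@H](O)[C@H]1O | intermediate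
6 | methyl (5R,6S)-6-hydroxy-5-(triethylsilyloxy)cyclohexa-1,3-diene-1-carboxylate | COC(=O)C1=CC=C[C@@H](O[Si](CC)(CC)CC)[C@H]1O | intermediate
7 | (1S,6R)-2-(hydroxymethyl)-6-(triethylsilyloxy)cyclohexa-2,4-dien-1-ol | OCC1=CC=C[C@@H](O[Si](CC)(CC)CC)[C@H]1O | intermediate
8 | (1R,2R,3R,6S)-1-(hydroxymethyl)-3-(triethylsilyloxy)-7-oxabicyclo[4.1.0]hept-4-en-2-ol (oxirane O, 2-OH and 3-OSiEt3 on one face) | OC[C@]12O[C@H]1C=C[C@@H](O[Si](CC)(CC)CC)[C@H]2O | intermediate
9 | [(1S,2R,3R,6S)-2-(benzoyloxy)-3-(triethylsilyloxy)-7-oxabicyclo[4.1.0]hept-4-en-1-yl]methyl benzoate | O=C(OC[C@]12O[C@H]1C=C[C@@H](O[Si](CC)(CC)CC)[C@H]2OC(=O)c1ccccc1)c1ccccc1 | intermediate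
10 | [(1S,2R,3R,6S)-2-(benzoyloxy)-3-hydroxy-7-oxabicyclo[4.1.0]hept-4-en-1-yl]methyl benzoate | O=C(OC[C@]12O[C@H]1C=C[C@@H](O)[C@H]2OC(=O)c1ccccc1)c1ccccc1 | target

**Totals and risks**

Total step count: 6. Longest linear sequence: 6 (fully linear from tropone).

Steps most likely to fail:

Step 2 (the proposed new cascade; possible diversion to hydroxytropolones, Michael adducts or simple epoxide methanolysis). The fallback uses known chemistry, sets out from 3 and comes back at 5. MgBr2·OEt2 (Et2O, −20 °C) opens the ketone-activated oxirane at the α-carbon with inversion to give rac-2-bromo-4,5-epoxy-3-hydroxycyclohept-6-en-1-one F3. TBSOTf/2,6-lutidine protects it as rac-2-bromo-3-(tert-butyldimethylsilyloxy)-4,5-epoxycyclohept-6-en-1-one F4. NaOMe/MeOH then effects the classical quasi-Favorskii (semibenzilic) contraction of an α-bromo ketone without enolisable α′-H, followed by the same E1cB opening of the remaining oxirane, to rac-methyl cis-6-(tert-butyldimethylsilyloxy)-5-hydroxycyclohexa-1,3-diene-1-carboxylate F5. TBAF/AcOH returns 5.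

Step 1 (the cobalt step on an α-keto endoperoxide may be diverted by loss of the acidic bridgehead hydrogen, Kornblum–DeLaMare type, towards 5-hydroxytropolone). The fallback sets out from 2, now isolated cold, and comes back at 3. The ketone is first reduced with NaBH4/CeCl3 (MeOH, −78 °C; the peroxide survives borohydride) to 6,7-dioxabicyclo[3.2.2]nona-3,8-dien-2-ol F1 (either carbinol epimer). This non-enolisable endoperoxide is rearranged with CoTPP to syn-2,3:4,5-diepoxycyclohept-6-en-1-ol F2, and Dess–Martin oxidation gives 3.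

Step 3 (the selectivity factor of the catalytic silylation is untested on this diene diol). The fallback sets out from 5 and comes back at 8.
- Et3SiCl/imidazole (DMF, −40 °C) silylates the distal hydroxyl of both enantiomers, the usual site selectivity for 3-substituted cis-cyclohexadienediols. This gives 6 together with methyl (5S,6R)-6-hydroxy-5-(triethylsilyloxy)cyclohexa-1,3-diene-1-carboxylate F6.
- DIBAL-H then gives 7 together with (1R,6S)-2-(hydroxymethyl)-6-(triethylsilyloxy)cyclohexa-2,4-dien-1-ol F7.
- The racemic diol is resolved in the epoxidation itself under Sharpless conditions (Ti(OiPr)4, L-(+)-DIPT, TBHP 0.6 equiv, 4 Å MS, CH2Cl2, −20 °C). By the Sharpless face rule, L-(+)-tartrate delivers oxygen to the hydroxyl-syn face of 7 only, so 8 forms and F7 is left behind.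

Further compounds
F1 | step 1 | rac-6,7-dioxabicyclo[3.2.2]nona-3,8-dien-2-ol (carbinol centre unassigned, re-oxidised later) | OC1C=C[C@@H]2C=C[C@H]1OO2
F2 | step 1 | rac-syn-2,3:4,5-diepoxycyclohept-6-en-1-ol (carbinol centre unassigned) | OC1C=C[C@H]2O[C@H]2[C@H]3O[C@@H]13
F3 | step 2 | rac-2-bromo-4,5-epoxy-3-hydroxycyclohept-6-en-1-one (Br trans to OH, OH cis to the oxirane) | O=C1C=C[C@H]2O[C@H]2[C@@H](O)[C@@H]1Br
F4 | step 2 | rac-2-bromo-3-(tert-butyldimethylsilyloxy)-4,5-epoxycyclohept-6-en-1-one | O=C1C=C[C@H]2O[C@H]2[C@@H](O[Si](C)(C)C(C)(C)C)[C@@H]1Br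
F5 | step 2 | rac-methyl cis-6-(tert-butyldimethylsilyloxy)-5-hydroxycyclohexa-1,3-diene-1-carboxylate | COC(=O)C1=CC=C[C@@H](O)[C@H]1O[Si](C)(C)C(C)(C)C
F6 | step 3 | methyl (5S,6R)-6-hydroxy-5-(triethylsilyloxy)cyclohexa-1,3-diene-1-carboxylate | COC(=O)C1=CC=C[C@H](O[Si](CC)(CC)CC)[C@@H]1O
F7 | step 3 | (1R,6S)-2-(hydroxymethyl)-6-(triethylsilyloxy)cyclohexa-2,4-dien-1-ol | OCC1=CC=C[C@H](O[Si](CC)(CC)CC)[C@@H]1O
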